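**Retrosynthetic overview**

- The strategy rests on the only ring: the 3‑monosubstituted furan carried on C18 (chain numbered C1, an isopropyl methyl, to C18, furan C3). Its ring C3=C4 bond is cut back to two terminal alkenes, the C18 exocyclic methylene and the vinyl group of a mixed ethyl acrolein acetal; ring‑closing metathesis then loss of ethanol forms this ring last.
- The two skipped enones (C4=O and C12=O, each β,γ to an E‑trisubstituted alkene) travel as silyl‑protected carbinols and are unmasked by one double oxidation just before the metathesis.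
- C16–C17 and C18: allylic bromide plus the dianion of methallyl alcohol. E‑C14=C15 and C16: Negishi carboalumination/hydroxymethylation of a terminal alkyne. C12–C13: zinc propargylation of the C12 aldehyde.
- C4–C5: α‑selective allylbarium addition to 3‑methylbutanal. C5–C12, the C10 (S) centre and E‑C6=C7 come from (S)‑citronellol through SeO2 oxidation of its E‑methyl group.

Key step: step 15

Assumption: the carbinol centres at C4 and C12 and the acetal carbon are formed without control and carried as epimer mixtures, since all three become trigonal in the target; C10 (S) is never touched.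

**Route**

Step 1
Reactants: 1 (S)-citronellol
Product: 2 tert-butyl{[(3S)-3,7-dimethyloct-6-en-1-yl]oxy}dimethylsilane
Conditions: TBSCl, imidazole, DMF, rt
Reagents that add atoms: tert-butyldimethylsilyl chloride, CC(C)(C)[Si](C)(C)Cl
Why: Imidazole-promoted silylation masks the primary hydroxyl (future C12) so that it survives the allylic oxidation and the organobarium step.

Step 2
Reactants: 2 tert-butyl{[(3S)-3,7-dimethyloct-6-en-1-yl]oxy}dimethylsilane
Product: 3 (2E,6S)-8-[(tert-butyldimethylsilyl)oxy]-2,6-dimethyloct-2-en-1-ol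
Conditions: SeO2 (0.1 equiv), t-BuOOH (3 equiv), salicylic acid (0.1 equiv), CH2Cl2, rt
Reagents that add atoms: tert-butyl hydroperoxide, CC(C)(C)OO (oxygen relayed by catalytic selenium dioxide, O=[Se]=O)
Why: The SeO2 allylic oxidation (ene reaction followed by [2,3]-sigmatropic shift) should hydroxylate the methyl group trans to the chain, which fixes E-C6=C7 and makes C5 a CH2OH.

Step 3
Reactants: 3 (2E,6S)-8-[(tert-butyldimethylsilyl)oxy]-2,6-dimethyloct-2-en-1-ol
Product: 4 tert-butyl{[(3S,6E)-8-chloro-3,7-dimethyloct-6-en-1-yl]oxy}dimethylsilane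
Conditions: PPh3, N-chlorosuccinimide, THF, 0 °C to rt
Reagents that add atoms: N-chlorosuccinimide, O=C1CCC(=O)N1Cl
Why: Appel-type chlorination displaces the primary oxyphosphonium by SN2, so the chloride should form without allylic transposition or loss of alkene geometry.

Step 4
Reactants: 4 tert-butyl{[(3S,6E)-8-chloro-3,7-dimethyloct-6-en-1-yl]oxy}dimethylsilane; 5 3-methylbutanal
Product: 7 (6E,10S)-12-[(tert-butyldimethylsilyl)oxy]-2,6,10-trimethyldodec-6-en-4-ol as both C4 epimers, via allylbarium chloride 6 (not isolated)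
Conditions: BaI2, lithium biphenylide (2 equiv, stock solution), THF, rt; then 4, −78 °C; then 5, −78 °C; aq. NH4Cl
Reagents that add atoms: none
Why: Allylbarium reagents add to aldehydes through the unsubstituted α-carbon with retention of alkene geometry (Grignard-type addition with regiochemistry opposite to allylmagnesium or allylzinc), so the C4–C5 bond should form as the linear E-homoallylic alcohol; the C4 configuration is not controlled and is erased in step 14.

Step 5
Reactants: 7 (6E,10S)-12-[(tert-butyldimethylsilyl)oxy]-2,6,10-trimethyldodec-6-en-4-ol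
Product: 8 (3S,6E)-3,7,11-trimethyldodec-6-ene-1,9-diol
Conditions: TBAF, THF, rt
Reagents that add atoms: none
Why: Fluoride-induced desilylation frees the primary C12 hydroxyl under conditions harmless to the alkene and the secondary alcohol.

Step 6
Reactants: 8 (3S,6E)-3,7,11-trimethyldodec-6-ene-1,9-diol
Product: 9 (3S,6E)-9-hydroxy-3,7,11-trimethyldodec-6-enal
Conditions: TEMPO (0.1 equiv), PhI(OAc)2 (1.1 equiv), CH2Cl2, rt
Reagents that add atoms: none
Why: The oxoammonium (TEMPO/PhI(OAc)2) oxidation is much faster for primary than for secondary alcohols, so only C12 should reach the aldehyde; the C10 centre is β to the carbonyl and cannot epimerise.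

Step 7
Reactants: 9 (3S,6E)-9-hydroxy-3,7,11-trimethyldodec-6-enal; 10 3-bromoprop-1-yne
Product: 12 (6S,9E)-6,10,14-trimethylpentadec-9-en-1-yne-4,12-diol as epimers at both carbinols, via allenylzinc bromide 11 (not isolated)
Conditions: Zn dust, THF/sat. aq. NH4Cl, 0 °C to rt
Reagents that add atoms: none
Why: In this Barbier propargylation the allenylzinc species adds through its γ-carbon (SE2′) to give the homopropargylic alcohol, tolerates the free C4 hydroxyl and forms the C12–C13 bond; the C12 configuration is irrelevant.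

Step 8
Reactants: 12 (6S,9E)-6,10,14-trimethylpentadec-9-en-1-yne-4,12-diol
Product: 13 (6S,9E)-4,12-bis[(tert-butyldimethylsilyl)oxy]-6,10,14-trimethylpentadec-9-en-1-yne
Conditions: TBSOTf (2.5 equiv), 2,6-lutidine, CH2Cl2, −78 to 0 °C
Reagents that add atoms: tert-butyldimethylsilyl trifluoromethanesulfonate, CC(C)(C)[Si](C)(C)OS(=O)(=O)C(F)(F)F
Why: Silyl triflate with a hindered base silylates both secondary alcohols in one operation, so the future ketone carbons are inert to the organoaluminium and organolithium reagents that follow.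

Step 9
Reactants: 13 (6S,9E)-4,12-bis[(tert-butyldimethylsilyl)oxy]-6,10,14-trimethylpentadec-9-en-1-yne
Product: 16 (2E,7S,10E)-5,13-bis[(tert-butyldimethylsilyl)oxy]-3,7,11,15-tetramethylhexadeca-2,10-dien-1-ol, via alkenyldimethylalane 14 (not isolated), via lithium alkenyl(butyl)dimethylalanate 15 (not isolated)
Conditions: Me3Al, Cp2ZrCl2 (0.3 equiv), CH2Cl2, 0 °C to rt; then n-BuLi, THF, −78 °C; then (CH2O)n, −78 °C to rt
Reagents that add atoms: trimethylaluminium, C[Al](C)C; formaldehyde (as paraformaldehyde), C=O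
Why: Negishi zirconium-catalysed carboalumination adds methyl and aluminium syn across the terminal alkyne with methyl on the internal carbon (C14), and hydroxymethylation of the derived alanate proceeds with retention, which fixes E-C14=C15 and adds C16.

Step 10
Reactants: 16 (2E,7S,10E)-5,13-bis[(tert-butyldimethylsilyl)oxy]-3,7,11,15-tetramethylhexadeca-2,10-dien-1-ol
Product: 17 (2E,7S,10E)-1-bromo-5,13-bis[(tert-butyldimethylsilyl)oxy]-3,7,11,15-tetramethylhexadeca-2,10-diene
Conditions: CBr4, PPh3, 2,6-lutidine, CH2Cl2, −20 °C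
Reagents that add atoms: carbon tetrabromide, BrC(Br)(Br)Br
Why: The Appel reaction converts the primary allylic alcohol into the bromide by SN2 without transposition, and the neutral buffered medium leaves both silyl ethers in place.

Step 11
Reactants: 17 (2E,7S,10E)-1-bromo-5,13-bis[(tert-butyldimethylsilyl)oxy]-3,7,11,15-tetramethylhexadeca-2,10-diene; 18 2-methylprop-2-en-1-ol
Product: 20 (5E,10S,13E)-8,16-bis[(tert-butyldimethylsilyl)oxy]-6,10,14,18-tetramethyl-2-methylidenenonadeca-5,13-dien-1-ol, via dilithiated 2-methylprop-2-en-1-ol 19 (not isolated)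
Conditions: 18 (3 equiv), n-BuLi (2 equiv per 18), TMEDA, Et2O, 0 °C to rt; then 17, THF, −78 °C to rt
Reagents that add atoms: none
Why: Alkoxide-directed lithiation of the methyl group gives the allyl/alkoxide dianion, whose carbon terminus should alkylate the primary allylic bromide at the bromine-bearing carbon (SN2; the SN2′ site is fully substituted), forming C16–C17 and installing C18 with its methylene and CH2OH.

Step 12
Reactants: 20 (5E,10S,13E)-8,16-bis[(tert-butyldimethylsilyl)oxy]-6,10,14,18-tetramethyl-2-methylidenenonadeca-5,13-dien-1-ol; 21 3,3-diethoxyprop-1-ene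
Product: 22 (5E,10S,13E)-8,16-bis[(tert-butyldimethylsilyl)oxy]-1-[(1-ethoxyprop-2-en-1-yl)oxy]-6,10,14,18-tetramethyl-2-methylidenenonadeca-5,13-diene as both acetal epimers
Conditions: 21 (10 equiv), PPTS (5 mol%), toluene, 40 °C, reduced pressure (removal of EtOH)
Reagents that add atoms: none
Why: Acid-catalysed transacetalisation, driven by excess acetal and removal of ethanol, converts the only free hydroxyl into the mixed allyl acrolein acetal; the new acetal centre is uncontrolled and disappears on aromatisation.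

Step 13
Reactants: 22 (5E,10S,13E)-8,16-bis[(tert-butyldimethylsilyl)oxy]-1-[(1-ethoxyprop-2-en-1-yl)oxy]-6,10,14,18-tetramethyl-2-methylidenenonadeca-5,13-diene
Product: 23 (6E,10S,14E)-18-{[(1-ethoxyprop-2-en-1-yl)oxy]methyl}-2,6,10,14-tetramethylnonadeca-6,14,18-triene-4,12-diol
Conditions: TBAF (4 equiv), THF, rt
Reagents that add atoms: none
Why: Fluoride desilylation removes both secondary silyl ethers under basic conditions that the acid-labile mixed acetal tolerates.

Step 14
Reactants: 23 (6E,10S,14E)-18-{[(1-ethoxyprop-2-en-1-yl)oxy]methyl}-2,6,10,14-tetramethylnonadeca-6,14,18-triene-4,12-diol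
Product: 24 (6E,10S,14E)-18-{[(1-ethoxyprop-2-en-1-yl)oxy]methyl}-2,6,10,14-tetramethylnonadeca-6,14,18-triene-4,12-dione as both acetal epimers
Conditions: Dess–Martin periodinane (3 equiv), pyridine, CH2Cl2, 0 °C to rt
Reagents that add atoms: none
Why: Buffered Dess–Martin oxidation converts both homoallylic alcohols into β,γ-unsaturated ketones without the acid or base that would move the alkenes into conjugation or cleave the acetal.

Step 15
Reactants: 24 (6E,10S,14E)-18-{[(1-ethoxyprop-2-en-1-yl)oxy]methyl}-2,6,10,14-tetramethylnonadeca-6,14,18-triene-4,12-dione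
Product: 25 (6E,10S,14E)-17-(5-ethoxy-2,5-dihydrofuran-3-yl)-2,6,10,14-tetramethylheptadeca-6,14-diene-4,12-dione as both acetal epimers
Conditions: second-generation Grubbs catalyst RuCl2(=CHPh)(PCy3)(H2IMes) (5 mol%), 1,4-benzoquinone (10 mol%), degassed CH2Cl2 (0.005 M), 40 °C; filtration through Et3N-deactivated silica
Reagents that add atoms: none
Why: The ruthenium benzylidene should exchange onto the monosubstituted vinyl group of the acrolein acetal, the new alkylidene adds [2+2] to the 1,1-disubstituted C18 methylene, and cycloreversion of the ruthenacyclobutane releases ethene and the ring alkene that becomes the furan C3=C4 bond. The closest known reaction type is ring-closing olefin metathesis of mixed allyl acrolein acetals to 2-alkoxy-2,5-dihydrofurans. The single ring closes as a five-membered ring by intramolecular metathesis, with the oxygen and the acetal carbon already in the tether. No new stereocentre is formed; the acetal carbon remains an epimer mixture that step 16 erases, and C10 is remote. The step needs chemoselectivity among four alkenes, which the substrate secures because only the two terminal alkenes can load ruthenium and close a five-membered ring, whereas the hindered trisubstituted C6=C7 and C14=C15 alkenes could only close rings of eight or more atoms. The neutral medium with benzoquinone as hydride scavenger should keep both skipped enones deconjugated and the acetal intact.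

Step 16
Reactants: 25 (6E,10S,14E)-17-(5-ethoxy-2,5-dihydrofuran-3-yl)-2,6,10,14-tetramethylheptadeca-6,14-diene-4,12-dione
Product: 26 idiadione, (6E,10S,14E)-17-(furan-3-yl)-2,6,10,14-tetramethylheptadeca-6,14-diene-4,12-dione
Conditions: PPTS (10 mol%), CH2Cl2, rt
Reagents that add atoms: none
Why: Acid-catalysed ionisation of the cyclic acetal to an oxocarbenium ion and loss of a proton from the ring CH2 (elimination of ethanol) aromatises the dihydrofuran to the 3-substituted furan, and the weak acid should leave the skipped enones unconjugated.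

**Compound list**

1 | (S)-citronellol | OCC[C@@H](C)CCC=C(C)C | starting material
2 | tert-butyl{[(3S)-3,7-dimethyloct-6-en-1-yl]oxy}dimethylsilane | CC(C)=CCC[C@H](C)CCO[Si](C)(C)C(C)(C)C | intermediate
3 | (2E,6S)-8-[(tert-butyldimethylsilyl)oxy]-2,6-dimethyloct-2-en-1-ol | OC/C(C)=C/CC[C@H](C)CCO[Si](C)(C)C(C)(C)C | intermediate
4 | tert-butyl{[(3S,6E)-8-chloro-3,7-dimethyloct-6-en-1-yl]oxy}dimethylsilane | ClC/C(C)=C/CC[C@H](C)CCO[Si](C)(C)C(C)(C)C | intermediate
5 | 3-methylbutanal | CC(C)CC=O | starting material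
6 | chloro{(2E,6S)-8-[(tert-butyldimethylsilyl)oxy]-2,6-dimethyloct-2-en-1-yl}barium (not isolated) | Cl[Ba]C/C(C)=C/CC[C@H](C)CCO[Si](C)(C)C(C)(C)C | intermediate
7 | (6E,10S)-12-[(tert-butyldimethylsilyl)oxy]-2,6,10-trimethyldodec-6-en-4-ol (C4 epimers) | CC(C)CC(O)C/C(C)=C/CC[C@H](C)CCO[Si](C)(C)C(C)(C)C | intermediate
8 | (3S,6E)-3,7,11-trimethyldodec-6-ene-1,9-diol | CC(C)CC(O)C/C(C)=C/CC[C@H](C)CCO | intermediate
9 | (3S,6E)-9-hydroxy-3,7,11-trimethyldodec-6-enal | CC(C)CC(O)C/C(C)=C/CC[C@H](C)CC=O | intermediate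
10 | 3-bromoprop-1-yne | BrCC#C | starting material
11 | allenylzinc bromide (not isolated) | C=C=C[Zn]Br | intermediate
12 | (6S,9E)-6,10,14-trimethylpentadec-9-en-1-yne-4,12-diol | CC(C)CC(O)C/C(C)=C/CC[C@H](C)CC(O)CC#C | intermediate
13 | (6S,9E)-4,12-bis[(tert-butyldimethylsilyl)oxy]-6,10,14-trimethylpentadec-9-en-1-yne | CC(C)CC(O[Si](C)(C)C(C)(C)C)C/C(C)=C/CC[C@H](C)CC(O[Si](C)(C)C(C)(C)C)CC#C | intermediate
14 | dimethyl{(1E,6S,9E)-4,12-bis[(tert-butyldimethylsilyl)oxy]-2,6,10,14-tetramethylpentadeca-1,9-dien-1-yl}alane (not isolated) | CC(C)CC(O[Si](C)(C)C(C)(C)C)C/C(C)=C/CC[C@H](C)CC(O[Si](C)(C)C(C)(C)C)C/C(C)=C/[Al](C)C | intermediate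
15 | lithium butyldimethyl{(1E,6S,9E)-4,12-bis[(tert-butyldimethylsilyl)oxy]-2,6,10,14-tetramethylpentadeca-1,9-dien-1-yl}alanate (not isolated) | [Li+].CC(C)CC(O[Si](C)(C)C(C)(C)C)C/C(C)=C/CC[C@H](C)CC(O[Si](C)(C)C(C)(C)C)C/C(C)=C/[Al-](C)(C)CCCC | intermediate
16 | (2E,7S,10E)-5,13-bis[(tert-butyldimethylsilyl)oxy]-3,7,11,15-tetramethylhexadeca-2,10-dien-1-ol | CC(C)CC(O[Si](C)(C)C(C)(C)C)C/C(C)=C/CC[C@H](C)CC(O[Si](C)(C)C(C)(C)C)C/C(C)=C/CO | intermediate
17 | (2E,7S,10E)-1-bromo-5,13-bis[(tert-butyldimethylsilyl)oxy]-3,7,11,15-tetramethylhexadeca-2,10-diene | CC(C)CC(O[Si](C)(C)C(C)(C)C)C/C(C)=C/CC[C@H](C)CC(O[Si](C)(C)C(C)(C)C)C/C(C)=C/CBr | intermediate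
18 | 2-methylprop-2-en-1-ol (methallyl alcohol) | C=C(C)CO | starting material
19 | dilithiated 2-methylprop-2-en-1-ol, lithium 2-(lithiomethyl)prop-2-en-1-olate (not isolated) | [Li]CC(=C)CO[Li] | intermediate
20 | (5E,10S,13E)-8,16-bis[(tert-butyldimethylsilyl)oxy]-6,10,14,18-tetramethyl-2-methylidenenonadeca-5,13-dien-1-ol | CC(C)CC(O[Si](C)(C)C(C)(C)C)C/C(C)=C/CC[C@H](C)CC(O[Si](C)(C)C(C)(C)C)C/C(C)=C/CCC(=C)CO | intermediate
21 | 3,3-diethoxyprop-1-ene (acrolein diethyl acetal) | C=CC(OCC)OCC | starting material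
22 | (5E,10S,13E)-8,16-bis[(tert-butyldimethylsilyl)oxy]-1-[(1-ethoxyprop-2-en-1-yl)oxy]-6,10,14,18-tetramethyl-2-methylidenenonadeca-5,13-diene (acetal epimers) | CC(C)CC(O[Si](C)(C)C(C)(C)C)C/C(C)=C/CC[C@H](C)CC(O[Si](C)(C)C(C)(C)C)C/C(C)=C/CCC(=C)COC(OCC)C=C | intermediate
23 | (6E,10S,14E)-18-{[(1-ethoxyprop-2-en-1-yl)oxy]methyl}-2,6,10,14-tetramethylnonadeca-6,14,18-triene-4,12-diol | CC(C)CC(O)C/C(C)=C/CC[C@H](C)CC(O)C/C(C)=C/CCC(=C)COC(OCC)C=C | intermediate
24 | (6E,10S,14E)-18-{[(1-ethoxyprop-2-en-1-yl)oxy]methyl}-2,6,10,14-tetramethylnonadeca-6,14,18-triene-4,12-dione (metathesis precursor, acetal epimers) | CC(C)CC(=O)C/C(C)=C/CC[C@H](C)CC(=O)C/C(C)=C/CCC(=C)COC(OCC)C=C | intermediate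
25 | (6E,10S,14E)-17-(5-ethoxy-2,5-dihydrofuran-3-yl)-2,6,10,14-tetramethylheptadeca-6,14-diene-4,12-dione (acetal epimers) | CC(C)CC(=O)C/C(C)=C/CC[C@H](C)CC(=O)C/C(C)=C/CCC1=CC(OCC)OC1 | intermediate
26 | idiadione, (6E,10S,14E)-17-(furan-3-yl)-2,6,10,14-tetramethylheptadeca-6,14-diene-4,12-dione | CC(C)CC(=O)C/C(C)=C/CC[C@H](C)CC(=O)C/C(C)=C/CCc1ccoc1 | target

**Step count**

Total: 16 steps. Longest linear sequence: 16 steps, from (S)-citronellol 1.

**Steps most likely to fail**

Step 4 (allylbarium addition). Reductive homocoupling of the allylic chloride during metalation, or leakage of the allylbarium to the γ-adduct or to the Z-isomer, would erode the linear E-alcohol. The fallback reverses the polarity; it sets out from chloride 4 and rejoins the route at alcohol 7. 3-Methylbutanal 5 and propane-1,3-dithiol (BF3·OEt2, CH2Cl2) would give 2-(2-methylpropyl)-1,3-dithiane F1. Deprotonation (n-BuLi, THF, −30 °C) would give 2-lithio-2-(2-methylpropyl)-1,3-dithiane F2, which should alkylate 4 at the primary allylic carbon (Corey–Seebach alkylation) to tert-butyl{[(3S,6E)-3,7-dimethyl-8-[2-(2-methylpropyl)-1,3-dithian-2-yl]oct-6-en-1-yl]oxy}dimethylsilane F3. MeI and CaCO3 in aqueous MeCN would unmask (6E,10S)-12-[(tert-butyldimethylsilyl)oxy]-2,6,10-trimethyldodec-6-en-4-one F4, and NaBH4 in MeOH at 0 °C would reduce it to 7.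

Step 11 (dianion alkylation). SN2′ attack, bromine–lithium exchange or elimination could outrun C-alkylation of the bromide by the dianion. The fallback attaches C18 by carbomagnesiation instead; it sets out from alkyne 13 and rejoins the route at alcohol 20. Alanate 15, generated from 13 as in step 9, would be trapped with oxirane in place of formaldehyde to give (3E,8S,11E)-6,14-bis[(tert-butyldimethylsilyl)oxy]-4,8,12,16-tetramethylheptadeca-3,11-dien-1-ol F5. CBr4/PPh3 would give (3E,8S,11E)-1-bromo-6,14-bis[(tert-butyldimethylsilyl)oxy]-4,8,12,16-tetramethylheptadeca-3,11-diene F6, and magnesium in THF the Grignard reagent {(3E,8S,11E)-6,14-bis[(tert-butyldimethylsilyl)oxy]-4,8,12,16-tetramethylheptadeca-3,11-dien-1-yl}magnesium bromide F7. Addition of F7 across the bromomagnesium alkoxide of prop-2-yn-1-ol, catalysed by copper iodide CuI (alkyl to the internal alkyne carbon, then protonolysis), would deliver 20.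

Step 15 (ring-closing metathesis). Ruthenium hydride species could migrate the skipped-enone alkenes into conjugation, the ketone carbonyls could sequester the catalyst, or the acetal could ionise before ring closure. The fallback closes the furan before the ketones exist; it sets out from bis-silyl acetal 22 and rejoins the route at target 26. Metathesis of 22 with the second-generation Grubbs catalyst RuCl2(=CHPh)(PCy3)(H2IMes) would give 3-{(3E,8S,11E)-6,14-bis[(tert-butyldimethylsilyl)oxy]-4,8,12,16-tetramethylheptadeca-3,11-dien-1-yl}-5-ethoxy-2,5-dihydrofuran F8. PPTS in CH2Cl2 would aromatise it to 3-{(3E,8S,11E)-6,14-bis[(tert-butyldimethylsilyl)oxy]-4,8,12,16-tetramethylheptadeca-3,11-dien-1-yl}furan F9. TBAF would free (6E,10S,14E)-17-(furan-3-yl)-2,6,10,14-tetramethylheptadeca-6,14-diene-4,12-diol F10, and pyridine-buffered Dess–Martin oxidation would give 26.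

**Further compounds**

F1 | step 4 | 2-(2-methylpropyl)-1,3-dithiane | CC(C)CC1SCCCS1
F2 | step 4 | 2-lithio-2-(2-methylpropyl)-1,3-dithiane | [Li]C1(CC(C)C)SCCCS1
F3 | step 4 | tert-butyl{[(3S,6E)-3,7-dimethyl-8-[2-(2-methylpropyl)-1,3-dithian-2-yl]oct-6-en-1-yl]oxy}dimethylsilane | CC(C)CC1(SCCCS1)C/C(C)=C/CC[C@H](C)CCO[Si](C)(C)C(C)(C)C
F4 | step 4 | (6E,10S)-12-[(tert-butyldimethylsilyl)oxy]-2,6,10-trimethyldodec-6-en-4-one | CC(C)CC(=O)C/C(C)=C/CC[C@H](C)CCO[Si](C)(C)C(C)(C)C
F5 | step 11 | (3E,8S,11E)-6,14-bis[(tert-butyldimethylsilyl)oxy]-4,8,12,16-tetramethylheptadeca-3,11-dien-1-ol | CC(C)CC(O[Si](C)(C)C(C)(C)C)C/C(C)=C/CC[C@H](C)CC(O[Si](C)(C)C(C)(C)C)C/C(C)=C/CCO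
F6 | step 11 | (3E,8S,11E)-1-bromo-6,14-bis[(tert-butyldimethylsilyl)oxy]-4,8,12,16-tetramethylheptadeca-3,11-diene | CC(C)CC(O[Si](C)(C)C(C)(C)C)C/C(C)=C/CC[C@H](C)CC(O[Si](C)(C)C(C)(C)C)C/C(C)=C/CCBr
F7 | step 11 | {(3E,8S,11E)-6,14-bis[(tert-butyldimethylsilyl)oxy]-4,8,12,16-tetramethylheptadeca-3,11-dien-1-yl}magnesium bromide | CC(C)CC(O[Si](C)(C)C(C)(C)C)C/C(C)=C/CC[C@H](C)CC(O[Si](C)(C)C(C)(C)C)C/C(C)=C/CC[Mg]Br
F8 | step 15 | 3-{(3E,8S,11E)-6,14-bis[(tert-butyldimethylsilyl)oxy]-4,8,12,16-tetramethylheptadeca-3,11-dien-1-yl}-5-ethoxy-2,5-dihydrofuran | CC(C)CC(O[Si](C)(C)C(C)(C)C)C/C(C)=C/CC[C@H](C)CC(O[Si](C)(C)C(C)(C)C)C/C(C)=C/CCC1=CC(OCC)OC1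
F9 | step 15 | 3-{(3E,8S,11E)-6,14-bis[(tert-butyldimethylsilyl)oxy]-4,8,12,16-tetramethylheptadeca-3,11-dien-1-yl}furan | CC(C)CC(O[Si](C)(C)C(C)(C)C)C/C(C)=C/CC[C@H](C)CC(O[Si](C)(C)C(C)(C)C)C/C(C)=C/CCc1ccoc1
F10 | step 15 | (6E,10S,14E)-17-(furan-3-yl)-2,6,10,14-tetramethylheptadeca-6,14-diene-4,12-diol | CC(C)CC(O)C/C(C)=C/CC[C@H](C)CC(O)C/C(C)=C/CCc1ccoc1
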